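**Numbering used throughout:** 1 phloroglucinol; 2 its 3,5-bis(methoxymethyl) ether; 3 the silyl ether of 2; 4 allyl bromide; 5 the aryllithium from 3; 6 the C-allylated silyl ether; 7 the C-allylated phenol; 8 the ring A salicylaldehyde; 9 2',4'-dihydroxyacetophenone; 10 its 4-O-allyl ether; 11 the 3-C-allyl diol; 12 its 4-O-methoxymethyl ether; 13 the 2-O-methyl ether; 14 the silyl enol ether of 13; 15 the ring B bromo ketone; 16 the keto aldehyde; 17 the protected diallyl ketol; 18 its per-silylated form; 19 the free diallyl ketol; 20 2-methylbut-2-ene; 21 the target.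

## Analysis of the target

The target is a (3R)-3-hydroxyisoflavanone. Ring A, a phloroglucinol-type benzene, is fused to the dihydropyranone ring C (O1, C2H2, C3, C4=O), and C3 carries both a hydroxyl group and aryl ring B. Ring A has OH at C5 (hydrogen-bonded to the C4 carbonyl) and at C7, a prenyl group at C6 between them and hydrogen at C8; ring B has OMe at C2', prenyl at C3' and OH at C4'. C3 is the only stereocentre, a fully substituted carbinol bounded by C2, C4, C1' and OH. With no second stereo-element to relay from, it has to be set by catalyst control, and having no α-hydrogen it cannot epimerise by enolisation. It can still be lost by C3–C4 cleavage (retro-benzoin), acyloin shift or ionisation, because it is a tertiary benzylic alcohol para to the 4'-oxygen, and forcing acid or base would dehydrate ring C to the aromatic chromone. The two prenyl chains are each ortho to free phenols (C6 between 5-OH and 7-OH, C3' next to 4'-OH): acid closes them to 2,2-dimethylchromans and electrophilic halogen or oxygen reagents attack the trisubstituted alkenes. The synthesis is hard because the three oxygens of a symmetric ring A precursor must be told apart (side chain at C6, not C8), the quaternary carbinol must be made as one enantiomer, and the usual phenol deprotections clash with prenylphenols. The plan rests on the C6 and C3' side chains: each ArCH2–CH=CMe2 unit is carried as ArCH2–CH=CH2, which tolerates acid, base, carbenes and electrophilic bromine, and is converted to prenyl at the very end.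

## Retrosynthetic reasoning

**21 ⇒ 19 + 20.** The trisubstituted C=C bond of each side chain is cut, leaving a terminal allyl group on C6 and on C3' and taking both isopropylidene units from 20. Any other final bond would have to be made in the presence of prenylphenols. Cutting here means that everything before it sees only monosubstituted alkenes, and the last step is a neutral, catalytic alkene exchange on the unprotected polyphenol. The forward reaction must convert both allyl groups without moving the double bonds into conjugation.

**19 ⇒ 17.** The three aryl O–CH2OMe bonds (5-O, 7-O, 4'-O) are cut. The phenols must be masked for the ether formation and the carbene step, and on ring A the acetals also serve as directing groups. They are removed at this point, while the alkenes are still terminal, so no acetal cleavage is ever run on a prenylphenol. The forward step must free three phenols without ionising the tertiary benzylic ketol.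

**17 ⇒ 16.** The C3–C4 bond is cut. It is the one bond whose formation creates the stereocentre and closes ring C at once. The cut exposes an aldehyde on ring A (C4) and an aryl ketone (C3), the partners of an intramolecular crossed benzoin reaction under a chiral carbene catalyst. Cutting C3–C1' or C3–OH would instead call for arylation or hydroxylation of a hindered enolate, with the stereocontrol less well founded. The substrate 16 is achiral, so the forward step must discriminate the two faces of the ketone.

**16 ⇒ 8 + 15.** The O1–C2 ether bond is cut, giving a ring A phenol and a ring B primary α-bromo ketone. This is the convergent junction. It requires that in 8 the only free oxygen is the one that becomes O1.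

**15 ⇒ 13 ⇒ 12 ⇒ 11 ⇒ 10 ⇒ 9 + 4.** On ring B the C–Br bond is cut first (bromine delivered through enol ether 14). Then the two O–C bonds are cut: methyl on the chelated 2-O and acetal on 4-O, the order being fixed by the hydrogen bond between the 2-OH and the acetyl group. Last, the C3'–CH2 bond is traced to a [3,3] shift of an allyl group from the 4-oxygen of 10 to the ring carbon between the two oxygens. The allyl ether 10 comes from 9 and 4.

**8 ⇒ 7 ⇒ 6 ⇒ 3 + 4; 3 ⇒ 2 ⇒ 1.** On ring A the C4a–CHO bond is cut. In 7 the free phenol is para to the allyl group and its two ortho positions are equivalent, so ortho-formylation can give only one aldehyde, with CHO between the future O1 and the future O5. The C6–CH2 bond is traced to metalation of 3 at the one position flanked by both acetal oxygens (through 5) and substitution on 4. The silyl ether of 3 marks the oxygen that becomes O1. With three identical ethers, the two acetals flanking the aldehyde could not be distinguished later, so the desymmetrisation is done at the outset on triol 1, at the cost of a statistical first step.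

## Alternatives that were turned down

**Alternative 1:** Ring C is disconnected at O1–C8a and C4–C4a. Ring A enters as an aryne generated by fluoride from the silyl aryl triflate A2, and the partner is the hydroxy ester A3, which already holds the C3 centre. In the forward key step the primary alkoxide of A3 adds to the aryne at C8a (directed by the acetal oxygen at C5, which places the aryl anion at C4a), and that anion attacks the ester to give the tetrakis(methoxymethyl) ether A1.
- For: two ring bonds form in one operation, the route is highly convergent, and the stereocentre is never built on a hindered ketone. On convergence at the ring-forming step this route is stronger than the chosen one.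
- Against: A2 is a pentasubstituted benzene that needs the same oxygen differentiation as ring A here plus an ortho silyl/triflate pair. A3 needs its own enantioselective construction of an α-aryl-α-alkoxy ester. Its alkoxide can fragment by retro-aldol loss of the hydroxymethyl carbon, and the aryl anion can be protonated before it acylates.
- Decisive point: A1 carries acetals on three phenols and on the tertiary alcohol, to be removed by acid with both prenyl groups in place, which is the chroman-forming situation.
- Comparison: the chosen route is less convergent in the ring-forming step, but its acetal cleavage is run on 17, which has only allyl groups, and the tertiary alcohol is never protected.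

**Alternative 2:** C3–C4 and O1–C2 are disconnected. Ring B is the (R)-aryl oxirane A5 and ring A the benzodioxinone A6. In the forward key step a sec-alkyllithium–diamine base metalates the benzylic oxirane carbon, which is acylated by A6 with retention; the phenoxide released from the acetonide then opens the oxirane at its CH2 carbon (6-exo-tet) to give A4.
- For: the C3 configuration comes from a terminal aryl epoxide, a class reachable by dependable asymmetric methods, and the tertiary hydroxyl emerges free. On the source of chirality this route is at least as strong as a catalytic benzoin on a hindered ketone.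
- Against: the lithiated oxirane is a carbenoid on an electron-rich arene. The C3' prenyl CH2 of A5 is benzylic and allylic and competes for the base. The ketone formed is more electrophilic than A6, so double addition is a risk. A6 needs the same ring A oxygen differentiation.
- Decisive point: A4 still needs acid to remove two acetals, and fluoride for the silyl ether, with both prenyl groups present.
- Comparison: the chosen route uses only weak bases after the fragments are joined and finishes all deprotection before a prenyl group exists.

**Alternative 3:** Ring A is disconnected entirely, at C8–C8a and C4a–C5. The bis(silyloxy)diene A8 adds to the brominated dihydropyranone A9, with the diene CH2 terminus bonding to C8a and the ketene acetal carbon to C4a. Loss of bromide, the methoxy group and the silyl groups aromatises the adduct to A7.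
- For: the ring A pattern (5-OH, 6-prenyl, 7-OH, 8-H) is built, not selected among equivalent positions, and both ring A phenols emerge free. On this point it is stronger than the chosen route, which pays for oxygen differentiation with a statistical protection and a silyl on/off pair.
- Against: A9, an enantiopure 3-aryl-3-alkoxy pyranone with a vinylic bromide, needs a long sequence of its own. Its double bond is a vinylogous ester and a weak partner for an electron-rich diene, so heat or Lewis acid is needed, which the silyl ketene acetal of A8 tolerates poorly.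
- Decisive point: A7 keeps acetals on the tertiary alcohol and on the 4'-oxygen, so acid again meets two prenylphenols.
- Comparison: the chosen route reaches its cyclisation substrate 16 from two five-step fragments made from commodity phenols and never exposes a prenyl group to a deprotection.

Key step: step 14

Remark on the chemistry: the aminoindanol-derived triazolium salt of step 12 is written as its (5aR,10bS) antipode on the assumption that this antipode delivers the (3R) ketol; if the sense of induction is the opposite, the (5aS,10bR) salt is used and nothing else changes.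

## Route

Step 1
Reactants: 1 phloroglucinol
Product: 2 3,5-bis(methoxymethoxy)phenol
Conditions: NaH (2.0 equiv), MOMCl (2.0 equiv), DMF, 0 °C → rt
Reagents that add atoms: chloromethyl methyl ether (MOMCl), COCCl
Why: Williamson-type O-alkylation of the phenoxide by a hard chloromethyl ether. The distribution is statistical: the bis-ether is separated by chromatography and the mono- and tris-ether fractions are recycled, a price accepted at the first step on a commodity triol because it singles out the oxygen that becomes O1.

Step 2
Reactants: 2 3,5-bis(methoxymethoxy)phenol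
Product: 3 [3,5-bis(methoxymethoxy)phenoxy]tri(propan-2-yl)silane
Conditions: i-Pr3SiCl, imidazole, DMF, rt
Reagents that add atoms: chlorotri(propan-2-yl)silane, CC(C)[Si](Cl)(C(C)C)C(C)C
Why: Silylation of the single free phenol. The bulky triisopropylsilyl ether withstands n-BuLi and does not direct metalation, so it marks the future O1 and leaves the two acetals to steer the next step.

Step 3
Reactants: 3 [3,5-bis(methoxymethoxy)phenoxy]tri(propan-2-yl)silane; 4 allyl bromide
Product: 6 [3,5-bis(methoxymethoxy)-4-(prop-2-enyl)phenoxy]tri(propan-2-yl)silane, via aryllithium 5 (not isolated)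
Conditions: n-BuLi (1.1 equiv), THF, 0 °C; then CuI (10 mol %), allyl bromide, −78 °C → rt
Reagents that add atoms: none
Why: Directed ortho-metalation: the C–H flanked by both acetal oxygens is the most acidic and is doubly coordinated, so n-BuLi should remove it selectively. Copper-catalysed substitution of allyl bromide by the aryllithium then forms the aryl–CH2 bond para to the silyloxy group.

Step 4
Reactants: 6 [3,5-bis(methoxymethoxy)-4-(prop-2-enyl)phenoxy]tri(propan-2-yl)silane
Product: 7 3,5-bis(methoxymethoxy)-4-(prop-2-enyl)phenol
Conditions: n-Bu4NF (1.1 equiv), THF, 0 °C; aq NH4Cl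
Reagents that add atoms: none
Why: Fluoride-induced cleavage of an aryl silyl ether, driven by the Si–F bond and the phenoxide leaving group; the acetals and the terminal alkene are inert.

Step 5
Reactants: 7 3,5-bis(methoxymethoxy)-4-(prop-2-enyl)phenol
Product: 8 6-hydroxy-2,4-bis(methoxymethoxy)-3-(prop-2-enyl)benzaldehyde
Conditions: MgCl2 (anhydrous), Et3N, (CH2O)n, MeCN, reflux; aq citric acid work-up
Reagents that add atoms: formaldehyde (as paraformaldehyde), C=O
Why: Magnesium-mediated ortho-formylation of a phenol (Casnati–Skattebøl reaction): the magnesium phenoxide delivers formaldehyde to the ortho carbon and a second formaldehyde accepts hydride. The two ortho positions of 7 are equivalent, so only one aldehyde can form, with CHO between the free OH (future O1) and an acetal oxygen (future O5) and the allyl group para to the OH.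

Step 6
Reactants: 9 2',4'-dihydroxyacetophenone; 4 allyl bromide
Product: 10 1-[2-hydroxy-4-(prop-2-enyloxy)phenyl]ethanone
Conditions: K2CO3, acetone, reflux
Reagents that add atoms: none
Why: Williamson etherification; the 2-OH is held in a hydrogen bond to the acetyl group, so the more acidic, unchelated 4-OH reacts alone.

Step 7
Reactants: 10 1-[2-hydroxy-4-(prop-2-enyloxy)phenyl]ethanone
Product: 11 1-[2,4-dihydroxy-3-(prop-2-enyl)phenyl]ethanone
Conditions: PhNEt2, 200 °C, Ar
Reagents that add atoms: none
Why: Aromatic Claisen rearrangement ([3,3]-sigmatropic shift, then tautomerisation). The chelate ring localises double-bond character in the C3–C4 bond, so migration to C3, between the two oxygens, is expected to dominate over C5; any C5 isomer is removed here.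

Step 8
Reactants: 11 1-[2,4-dihydroxy-3-(prop-2-enyl)phenyl]ethanone
Product: 12 1-[2-hydroxy-4-(methoxymethoxy)-3-(prop-2-enyl)phenyl]ethanone
Conditions: MOMCl (1.1 equiv), i-Pr2NEt, CH2Cl2, 0 °C → rt
Reagents that add atoms: chloromethyl methyl ether (MOMCl), COCCl
Why: O-alkylation of the unchelated 4-OH; the hydrogen-bonded 2-OH is not engaged by the amine base at this temperature.

Step 9
Reactants: 12 1-[2-hydroxy-4-(methoxymethoxy)-3-(prop-2-enyl)phenyl]ethanone
Product: 13 1-[2-methoxy-4-(methoxymethoxy)-3-(prop-2-enyl)phenyl]ethanone
Conditions: MeI (excess), K2CO3, DMF, 40 °C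
Reagents that add atoms: iodomethane, CI
Why: Williamson methylation of the remaining chelated and flanked phenol, which needs the polar solvent and excess MeI; the acetal and the alkene are inert.

Step 10
Reactants: 13 1-[2-methoxy-4-(methoxymethoxy)-3-(prop-2-enyl)phenyl]ethanone
Product: 15 2-bromo-1-[2-methoxy-4-(methoxymethoxy)-3-(prop-2-enyl)phenyl]ethanone, via silyl enol ether 14 (not isolated)
Conditions: LiN(SiMe3)2 (1.1 equiv), THF, −78 °C; Me3SiCl; then NBS (1.05 equiv), −78 → 0 °C
Reagents that add atoms: N-bromosuccinimide, BrN1C(=O)CCC1=O
Why: α-Bromination of a ketone through its kinetic silyl enol ether. The enol ether is far more nucleophilic toward NBS than the terminal alkene or the arene, so bromine should go to the methyl carbon only, without free HBr that would threaten the acetal.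

Step 11
Reactants: 8 6-hydroxy-2,4-bis(methoxymethoxy)-3-(prop-2-enyl)benzaldehyde; 15 2-bromo-1-[2-methoxy-4-(methoxymethoxy)-3-(prop-2-enyl)phenyl]ethanone
Product: 16 6-{2-[2-methoxy-4-(methoxymethoxy)-3-(prop-2-enyl)phenyl]-2-oxoethoxy}-2,4-bis(methoxymethoxy)-3-(prop-2-enyl)benzaldehyde
Conditions: K2CO3 (1.5 equiv), acetone, rt
Reagents that add atoms: none
Why: Williamson etherification of the salicylaldehyde phenoxide with a primary α-bromo ketone (SN2 accelerated by the adjacent carbonyl), forming O1–C2. The mild base at room temperature avoids aldol closure to a benzofuran (Rap–Stoermer pathway).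

Step 12
Reactants: 16 6-{2-[2-methoxy-4-(methoxymethoxy)-3-(prop-2-enyl)phenyl]-2-oxoethoxy}-2,4-bis(methoxymethoxy)-3-(prop-2-enyl)benzaldehyde
Product: 17 (3R)-3-hydroxy-3-[2-methoxy-4-(methoxymethoxy)-3-(prop-2-enyl)phenyl]-5,7-bis(methoxymethoxy)-6-(prop-2-enyl)-2,3-dihydro-4H-chromen-4-one
Conditions: (5aR,10bS)-2-(pentafluorophenyl)-5a,10b-dihydro-4H,6H-indeno[2,1-b][1,2,4]triazolo[4,3-d][1,4]oxazin-2-ium tetrafluoroborate (15 mol %), Et3N (15 mol %), toluene, 25 °C, Ar
Reagents that add atoms: none
Why: Intramolecular crossed benzoin reaction under chiral N-heterocyclic carbene catalysis, the established way from salicylaldehyde-derived keto ethers to 3-hydroxychroman-4-ones: the carbene adds to the aldehyde and the Breslow intermediate attacks the aryl ketone in a 6-exo-trig closure, forming C3–C4 and releasing the catalyst. The C3 configuration is set by the catalyst, whose fused aminoindane shields one face of the acyl anion equivalent while the enol OH orients the ketone oxygen, so one ketone face is attacked. The weak amine base limits enolisation of the O–CH2–C=O unit and retro-benzoin erosion.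

Step 13
Reactants: 17 (3R)-3-hydroxy-3-[2-methoxy-4-(methoxymethoxy)-3-(prop-2-enyl)phenyl]-5,7-bis(methoxymethoxy)-6-(prop-2-enyl)-2,3-dihydro-4H-chromen-4-one
Product: 19 (3R)-3,5,7-trihydroxy-3-[4-hydroxy-2-methoxy-3-(prop-2-enyl)phenyl]-6-(prop-2-enyl)-2,3-dihydro-4H-chromen-4-one, via tetrakis(trimethylsilyl) ether 18 (not isolated)
Conditions: Me3SiOTf (8 equiv), 2,2'-bipyridyl (12 equiv), MeCN, 0 °C → rt; then H2O, rt
Reagents that add atoms: none
Why: Silyl triflate–bipyridyl cleavage of aryl methoxymethyl ethers: the buffered silyl triflate activates each acetal, the oxygens emerge as trimethylsilyl ethers, and water then removes every O–Si bond. No Brønsted acid strong enough to ionise the tertiary benzylic ketol or to add to the terminal alkenes is present, and C3 has no hydrogen to lose.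

Step 14
Reactants: 19 (3R)-3,5,7-trihydroxy-3-[4-hydroxy-2-methoxy-3-(prop-2-enyl)phenyl]-6-(prop-2-enyl)-2,3-dihydro-4H-chromen-4-one; 20 2-methylbut-2-ene
Product: 21 (3R)-3,5,7-trihydroxy-3-[4-hydroxy-2-methoxy-3-(3-methylbut-2-enyl)phenyl]-6-(3-methylbut-2-enyl)-2,3-dihydro-4H-chromen-4-one (CNP0157505.1)
Conditions: (H2IMes)Cl2Ru(=CH-C6H4-2-OiPr) (second-generation Hoveyda–Grubbs catalyst, 10 mol %), 2-methylbut-2-ene/CH2Cl2 (1:1), 25 → 35 °C, sealed tube, Ar
Reagents that add atoms: none
Why: Olefin cross-metathesis: the ruthenium alkylidene released from the precatalyst adds to each terminal alkene of 19 by [2+2] cycloaddition, and cycloreversion with 20 exchanges the terminal CH2 for an isopropylidene group, forming both trisubstituted C=C bonds and releasing propene. The closest known reaction type is the cross-metathesis of allylarenes, free ortho-allylphenols included, with 2-methylbut-2-ene to give prenylarenes. No ring is closed and no stereocentre is formed; C3 carries no hydrogen and the medium is neutral, so its configuration is untouched. Cross-metathesis must win over self-metathesis and over double-bond migration, which is secured by using 20 as co-solvent in very large excess near room temperature, so that each alkylidene meets 20 before it can couple two substrate molecules or decay to a hydride. Prenyl must win over crotyl: transfer of the ethylidene end of 20 gives a 1,2-disubstituted alkene that remains a good substrate and is converted further, whereas the trisubstituted prenyl alkene is essentially inert and accumulates. The phenols, the hydrogen-bonded ketone and the tertiary alcohol are tolerated by the ruthenium carbene, and the two allyl groups sit on different rings, too far apart for ring closure to compete with a partner present in excess.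

## Compound list

1 | phloroglucinol (benzene-1,3,5-triol) | Oc1cc(O)cc(O)c1 | starting material
2 | 3,5-bis(methoxymethoxy)phenol | COCOc1cc(O)cc(OCOC)c1 | intermediate
3 | [3,5-bis(methoxymethoxy)phenoxy]tri(propan-2-yl)silane | COCOc1cc(O[Si](C(C)C)(C(C)C)C(C)C)cc(OCOC)c1 | intermediate
4 | allyl bromide (3-bromoprop-1-ene) | C=CCBr | starting material
5 | {2,6-bis(methoxymethoxy)-4-[tri(propan-2-yl)silyloxy]phenyl}lithium | [Li]c1c(OCOC)cc(O[Si](C(C)C)(C(C)C)C(C)C)cc1OCOC | intermediate
6 | [3,5-bis(methoxymethoxy)-4-(prop-2-enyl)phenoxy]tri(propan-2-yl)silane | C=CCc1c(OCOC)cc(O[Si](C(C)C)(C(C)C)C(C)C)cc1OCOC | intermediate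
7 | 3,5-bis(methoxymethoxy)-4-(prop-2-enyl)phenol | C=CCc1c(OCOC)cc(O)cc1OCOC | intermediate
8 | 6-hydroxy-2,4-bis(methoxymethoxy)-3-(prop-2-enyl)benzaldehyde | C=CCc1c(OCOC)cc(O)c(C=O)c1OCOC | intermediate
9 | 2',4'-dihydroxyacetophenone [1-(2,4-dihydroxyphenyl)ethanone] | CC(=O)c1ccc(O)cc1O | starting material
10 | 1-[2-hydroxy-4-(prop-2-enyloxy)phenyl]ethanone | CC(=O)c1ccc(OCC=C)cc1O | intermediate
11 | 1-[2,4-dihydroxy-3-(prop-2-enyl)phenyl]ethanone | CC(=O)c1ccc(O)c(CC=C)c1O | intermediate
12 | 1-[2-hydroxy-4-(methoxymethoxy)-3-(prop-2-enyl)phenyl]ethanone | CC(=O)c1ccc(OCOC)c(CC=C)c1O | intermediate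
13 | 1-[2-methoxy-4-(methoxymethoxy)-3-(prop-2-enyl)phenyl]ethanone | CC(=O)c1ccc(OCOC)c(CC=C)c1OC | intermediate
14 | {1-[2-methoxy-4-(methoxymethoxy)-3-(prop-2-enyl)phenyl]ethenyloxy}trimethylsilane | C=C(O[Si](C)(C)C)c1ccc(OCOC)c(CC=C)c1OC | intermediate
15 | 2-bromo-1-[2-methoxy-4-(methoxymethoxy)-3-(prop-2-enyl)phenyl]ethanone | BrCC(=O)c1ccc(OCOC)c(CC=C)c1OC | intermediate
16 | 6-{2-[2-methoxy-4-(methoxymethoxy)-3-(prop-2-enyl)phenyl]-2-oxoethoxy}-2,4-bis(methoxymethoxy)-3-(prop-2-enyl)benzaldehyde | O=Cc1c(OCC(=O)c2ccc(OCOC)c(CC=C)c2OC)cc(OCOC)c(CC=C)c1OCOC | intermediate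
17 | (3R)-3-hydroxy-3-[2-methoxy-4-(methoxymethoxy)-3-(prop-2-enyl)phenyl]-5,7-bis(methoxymethoxy)-6-(prop-2-enyl)-2,3-dihydro-4H-chromen-4-one | COc1c([C@@]2(O)COc3cc(OCOC)c(CC=C)c(OCOC)c3C2=O)ccc(OCOC)c1CC=C | intermediate
18 | (3R)-3-[2-methoxy-3-(prop-2-enyl)-4-(trimethylsilyloxy)phenyl]-6-(prop-2-enyl)-3,5,7-tris(trimethylsilyloxy)-2,3-dihydro-4H-chromen-4-one | COc1c([C@@]2(O[Si](C)(C)C)COc3cc(O[Si](C)(C)C)c(CC=C)c(O[Si](C)(C)C)c3C2=O)ccc(O[Si](C)(C)C)c1CC=C | intermediate
19 | (3R)-3,5,7-trihydroxy-3-[4-hydroxy-2-methoxy-3-(prop-2-enyl)phenyl]-6-(prop-2-enyl)-2,3-dihydro-4H-chromen-4-one | COc1c([C@@]2(O)COc3cc(O)c(CC=C)c(O)c3C2=O)ccc(O)c1CC=C | intermediate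
20 | 2-methylbut-2-ene | CC=C(C)C | starting material
21 | (3R)-3,5,7-trihydroxy-3-[4-hydroxy-2-methoxy-3-(3-methylbut-2-enyl)phenyl]-6-(3-methylbut-2-enyl)-2,3-dihydro-4H-chromen-4-one (CNP0157505.1) | COc1c([C@@]2(O)COc3cc(O)c(CC=C(C)C)c(O)c3C2=O)ccc(O)c1CC=C(C)C | target

## Step count and least certain steps

Total step count: 14. Longest linear sequence: 9 steps (steps 1–5 then 11–14; the ring B branch, steps 6–10 then 11–14, is equally long).

**Step 14 (key step).** Ruthenium hydride species formed on catalyst decay may move the terminal double bonds into conjugation with the rings, after which metathesis gives chain-shortened alkenes. The chelating 5-OH/C4=O pair or the phenols may also tie up ruthenium, so that one allyl group stays unconverted. The fallback inverts the last two steps. It sets out from 17, in which all three phenols are capped. Cross-metathesis with 20 under the same catalyst should give (3R)-3-hydroxy-3-[2-methoxy-4-(methoxymethoxy)-3-(3-methylbut-2-enyl)phenyl]-5,7-bis(methoxymethoxy)-6-(3-methylbut-2-enyl)-2,3-dihydro-4H-chromen-4-one F1. The buffered Me3SiOTf/2,2'-bipyridyl cleavage of step 13, followed by water, involves no protic acid strong enough to cyclise a prenylphenol and brings the sequence back to the route at 21.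

**Step 12.** Facial selectivity may be poor, or closure slow, because the ketone is flanked by the ortho methoxy group and twisted out of conjugation and the aldehyde is electron-rich with two ortho oxygens; base-induced aldol closure of the O–CH2–C=O unit onto the aldehyde may then compete. The fallback separates ring closure from stereocontrol. It sets out from 16. An achiral carbene precursor (2-mesityl-6,7-dihydro-5H-pyrrolo[2,1-c][1,2,4]triazol-2-ium chloride, Et3N, toluene) should give the racemic ketol 3-hydroxy-3-[2-methoxy-4-(methoxymethoxy)-3-(prop-2-enyl)phenyl]-5,7-bis(methoxymethoxy)-6-(prop-2-enyl)-2,3-dihydro-4H-chromen-4-one F2. This is resolved by preparative chromatography on a cellulose tris(3,5-dimethylphenylcarbamate) phase; the (3R) half is 17, where the route is rejoined, and the (3S)-enantiomer F3 is set aside.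

**Step 13.** The tertiary benzylic C3–O bond may ionise, with loss of water toward the aromatic chromone, or an acyloin shift may occur under Lewis acid activation; cleavage of the electron-rich 4'-acetal may be incomplete. The fallback exchanges the acetals for silyl ethers before the carbinol exists. It sets out from 16.
- HCl in MeOH at rt removes the three acetals and gives 2,4-dihydroxy-6-{2-[4-hydroxy-2-methoxy-3-(prop-2-enyl)phenyl]-2-oxoethoxy}-3-(prop-2-enyl)benzaldehyde F4.
- t-BuMe2SiOTf and 2,6-lutidine give the tris(tert-butyldimethylsilyl) ether 2,4-bis(tert-butyldimethylsilyloxy)-6-{2-[4-(tert-butyldimethylsilyloxy)-2-methoxy-3-(prop-2-enyl)phenyl]-2-oxoethoxy}-3-(prop-2-enyl)benzaldehyde F5.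
- The benzoin closure under the conditions of step 12 gives (3R)-5,7-bis(tert-butyldimethylsilyloxy)-3-[4-(tert-butyldimethylsilyloxy)-2-methoxy-3-(prop-2-enyl)phenyl]-3-hydroxy-6-(prop-2-enyl)-2,3-dihydro-4H-chromen-4-one F6.
- n-Bu4NF buffered with AcOH in THF at 0 °C removes the silyl groups and returns to the route at 19.

**Step 3.** Unreacted aryllithium may take a proton from the benzylic and allylic CH2 of the product, leading to double-bond migration; lithium–bromine exchange with allyl bromide and metalation beside the silyloxy group are further possibilities. The fallback replaces the organolithium substitution by a cross-coupling. It sets out from 3, whose lithio derivative 5 is quenched with I2 to give the aryl iodide [4-iodo-3,5-bis(methoxymethoxy)phenoxy]tri(propan-2-yl)silane F7. Stille coupling of F7 with allyltributylstannane (Pd(PPh3)4, CuI, CsF, DMF, 45 °C) returns to the route at 6.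

**Step 10.** If enol ether formation is incomplete, electrophilic bromine may attack the electron-rich ring B or add to the alkene, and a second bromination at the α-carbon is possible. The fallback avoids electrophilic halogen and forms the O1–C2 bond by carbene O–H insertion. It sets out from 13.
- LiN(SiMe3)2 followed by 2,2,2-trifluoroethyl trifluoroacetate gives 4,4,4-trifluoro-1-[2-methoxy-4-(methoxymethoxy)-3-(prop-2-enyl)phenyl]butane-1,3-dione F8.
- Diazo transfer with 4-acetamidobenzenesulfonyl azide (Et3N, H2O, MeCN) and loss of the trifluoroacetyl group gives 2-diazo-1-[2-methoxy-4-(methoxymethoxy)-3-(prop-2-enyl)phenyl]ethanone F9.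
- Rh2(OAc)4-catalysed insertion of the derived carbene into the O–H bond of phenol 8 (CH2Cl2, rt) returns to the route at 16, bypassing 15.

## Further compounds

F1 | step 14 | (3R)-3-hydroxy-3-[2-methoxy-4-(methoxymethoxy)-3-(3-methylbut-2-enyl)phenyl]-5,7-bis(methoxymethoxy)-6-(3-methylbut-2-enyl)-2,3-dihydro-4H-chromen-4-one | COc1c([C@@]2(O)COc3cc(OCOC)c(CC=C(C)C)c(OCOC)c3C2=O)ccc(OCOC)c1CC=C(C)C
F2 | step 12 | racemic 3-hydroxy-3-[2-methoxy-4-(methoxymethoxy)-3-(prop-2-enyl)phenyl]-5,7-bis(methoxymethoxy)-6-(prop-2-enyl)-2,3-dihydro-4H-chromen-4-one | COc1c(C2(O)COc3cc(OCOC)c(CC=C)c(OCOC)c3C2=O)ccc(OCOC)c1CC=C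
F3 | step 12 | (3S)-3-hydroxy-3-[2-methoxy-4-(methoxymethoxy)-3-(prop-2-enyl)phenyl]-5,7-bis(methoxymethoxy)-6-(prop-2-enyl)-2,3-dihydro-4H-chromen-4-one | COc1c([C@]2(O)COc3cc(OCOC)c(CC=C)c(OCOC)c3C2=O)ccc(OCOC)c1CC=C
F4 | step 13 | 2,4-dihydroxy-6-{2-[4-hydroxy-2-methoxy-3-(prop-2-enyl)phenyl]-2-oxoethoxy}-3-(prop-2-enyl)benzaldehyde | O=Cc1c(OCC(=O)c2ccc(O)c(CC=C)c2OC)cc(O)c(CC=C)c1O
F5 | step 13 | 2,4-bis(tert-butyldimethylsilyloxy)-6-{2-[4-(tert-butyldimethylsilyloxy)-2-methoxy-3-(prop-2-enyl)phenyl]-2-oxoethoxy}-3-(prop-2-enyl)benzaldehyde | O=Cc1c(OCC(=O)c2ccc(O[Si](C)(C)C(C)(C)C)c(CC=C)c2OC)cc(O[Si](C)(C)C(C)(C)C)c(CC=C)c1O[Si](C)(C)C(C)(C)C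
F6 | step 13 | (3R)-5,7-bis(tert-butyldimethylsilyloxy)-3-[4-(tert-butyldimethylsilyloxy)-2-methoxy-3-(prop-2-enyl)phenyl]-3-hydroxy-6-(prop-2-enyl)-2,3-dihydro-4H-chromen-4-one | COc1c([C@@]2(O)COc3cc(O[Si](C)(C)C(C)(C)C)c(CC=C)c(O[Si](C)(C)C(C)(C)C)c3C2=O)ccc(O[Si](C)(C)C(C)(C)C)c1CC=C
F7 | step 3 | [4-iodo-3,5-bis(methoxymethoxy)phenoxy]tri(propan-2-yl)silane | Ic1c(OCOC)cc(O[Si](C(C)C)(C(C)C)C(C)C)cc1OCOC
F8 | step 10 | 4,4,4-trifluoro-1-[2-methoxy-4-(methoxymethoxy)-3-(prop-2-enyl)phenyl]butane-1,3-dione | O=C(CC(=O)C(F)(F)F)c1ccc(OCOC)c(CC=C)c1OC
F9 | step 10 | 2-diazo-1-[2-methoxy-4-(methoxymethoxy)-3-(prop-2-enyl)phenyl]ethanone | [N-]=[N+]=CC(=O)c1ccc(OCOC)c(CC=C)c1OC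
A1 | alternative 1 | (3R)-3-(methoxymethoxy)-3-[2-methoxy-4-(methoxymethoxy)-3-(3-methylbut-2-enyl)phenyl]-5,7-bis(methoxymethoxy)-6-(3-methylbut-2-enyl)-2,3-dihydro-4H-chromen-4-one | COc1c([C@@]2(OCOC)COc3cc(OCOC)c(CC=C(C)C)c(OCOC)c3C2=O)ccc(OCOC)c1CC=C(C)C
A2 | alternative 1 | 3,5-bis(methoxymethoxy)-4-(3-methylbut-2-enyl)-2-(trimethylsilyl)phenyl trifluoromethanesulfonate | C[Si](C)(C)c1c(OS(=O)(=O)C(F)(F)F)cc(OCOC)c(CC=C(C)C)c1OCOC
A3 | alternative 1 | methyl (2R)-3-hydroxy-2-(methoxymethoxy)-2-[2-methoxy-4-(methoxymethoxy)-3-(3-methylbut-2-enyl)phenyl]propanoate | COC(=O)[C@@](CO)(OCOC)c1ccc(OCOC)c(CC=C(C)C)c1OC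
A4 | alternative 2 | (3R)-3-hydroxy-3-{2-methoxy-3-(3-methylbut-2-enyl)-4-[tri(propan-2-yl)silyloxy]phenyl}-5,7-bis(methoxymethoxy)-6-(3-methylbut-2-enyl)-2,3-dihydro-4H-chromen-4-one | COc1c([C@@]2(O)COc3cc(OCOC)c(CC=C(C)C)c(OCOC)c3C2=O)ccc(O[Si](C(C)C)(C(C)C)C(C)C)c1CC=C(C)C
A5 | alternative 2 | (2R)-2-{2-methoxy-3-(3-methylbut-2-enyl)-4-[tri(propan-2-yl)silyloxy]phenyl}oxirane | COc1c([C@@H]2CO2)ccc(O[Si](C(C)C)(C(C)C)C(C)C)c1CC=C(C)C
A6 | alternative 2 | 5,7-bis(methoxymethoxy)-2,2-dimethyl-6-(3-methylbut-2-enyl)-4H-1,3-benzodioxin-4-one | CC1(C)OC(=O)c2c(OCOC)c(CC=C(C)C)c(OCOC)cc2O1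
A7 | alternative 3 | (3R)-5,7-dihydroxy-3-(methoxymethoxy)-3-[2-methoxy-4-(methoxymethoxy)-3-(3-methylbut-2-enyl)phenyl]-6-(3-methylbut-2-enyl)-2,3-dihydro-4H-chromen-4-one | COc1c([C@@]2(OCOC)COc3cc(O)c(CC=C(C)C)c(O)c3C2=O)ccc(OCOC)c1CC=C(C)C
A8 | alternative 3 | 1-methoxy-2-(3-methylbut-2-enyl)-1,3-bis(trimethylsilyloxy)buta-1,3-diene | COC(O[Si](C)(C)C)=C(CC=C(C)C)C(=C)O[Si](C)(C)C
A9 | alternative 3 | (3R)-5-bromo-3-(methoxymethoxy)-3-[2-methoxy-4-(methoxymethoxy)-3-(3-methylbut-2-enyl)phenyl]-2,3-dihydro-4H-pyran-4-one | COc1c([C@@]2(OCOC)COC=C(Br)C2=O)ccc(OCOC)c1CC=C(C)C
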